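**Retrosynthetic overview**
- Target ⇐ one global hydride reduction (methyl ester, N-acyl oxazolidinone, two aryl pivalates) of a 1-aryl-tetralin that already carries all three stereocentres.
- Ring B of the tetralin (the only ring made) ⇐ acid-triggered C7'–C6 Friedel–Crafts closure of an (8S,7'E)-7',8'-dehydro-seco-lignan. The O-protonated trimethoxycinnamate stands in for the biosynthetic quinone methide, the E alkene relays C8 to C1, and C-protonation of the resulting enol sets C2.
- Seco-lignan ⇐ Evans alkylation (C7–C8 bond, sets C8) of a benzylidene-succinyl oxazolidinone with a ring A benzylic bromide.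
- Benzylidene succinate ⇐ Stobbe condensation of 3,4,5-trimethoxybenzaldehyde with dimethyl succinate; bromide ⇐ 5-hydroxyvanillin (bis-pivalate, reductive bromination).
- Order: both arenes are bought; C8–C8'/C7'=C8' (Stobbe) → C7–C8 (alkylation) → ring B closure → reduction.

Assumption: lignan-type locants are used (tetralin: aryl-bearing carbon = C1, so the target is (1S,2S,3S), i.e. 1,2-cis, 2,3-trans; open chain: C7–C9 = ring A unit, C7'–C9' = trimethoxyphenyl unit), and 5-hydroxyvanillin is taken as a catalogue chemical.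

**Step 1**
Reactants: 1 3,4,5-trimethoxybenzaldehyde; 2 dimethyl succinate
Product: 4 (E)-3-(methoxycarbonyl)-4-(3,4,5-trimethoxyphenyl)but-3-enoic acid, via paraconic ester lactone 3 (not isolated)
Conditions: NaOMe (2.2 equiv), MeOH, reflux; then aq. HCl
Reagents that add atoms: none
Why: Stobbe condensation, in which the succinate enolate adds to the aldehyde, the alkoxide lactonises to 3 and base-induced E1cB ring opening gives the half-ester with the aryl group cis to CH2CO2H (E, the usual thermodynamic outcome); no stereocentre is formed.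

**Step 2**
Reactants: 4 (E)-3-(methoxycarbonyl)-4-(3,4,5-trimethoxyphenyl)but-3-enoic acid; 5 (S)-4-benzyl-1,3-oxazolidin-2-one
Product: 7 methyl (E)-4-[(4S)-4-benzyl-2-oxo-1,3-oxazolidin-3-yl]-4-oxo-2-(3,4,5-trimethoxybenzylidene)butanoate, via mixed pivalic anhydride 6 (not isolated)
Conditions: t-BuCOCl, Et3N, THF, −20 °C; then 5, LiCl, −20 °C → rt
Reagents that add atoms: none
Why: Mixed-anhydride N-acylation of the oxazolidinone under mild LiCl/Et3N conditions, the nucleophile attacking the unhindered (non-pivaloyl) carbonyl of 6; the alkene geometry is untouched and no new stereocentre is formed.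

**Step 3**
Reactants: 8 3,4-dihydroxy-5-methoxybenzaldehyde (5-hydroxyvanillin)
Product: 9 5-formyl-3-methoxy-1,2-phenylene bis(2,2-dimethylpropanoate)
Conditions: t-BuCOCl (2.5 equiv), Et3N, DMAP (cat.), CH2Cl2, 0 °C → rt
Reagents that add atoms: pivaloyl chloride, CC(C)(C)C(=O)Cl
Why: DMAP-catalysed O-acylation of both phenols; the pivalates have no α-hydrogens, are hindered enough to survive the later enolate step, make O5 a weaker donor than OMe (so ring closure later goes para to OMe) and are removed in the final hydride step; no stereocentre is formed.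

**Step 4**
Reactants: 9 5-formyl-3-methoxy-1,2-phenylene bis(2,2-dimethylpropanoate)
Product: 11 5-(bromomethyl)-3-methoxy-1,2-phenylene bis(2,2-dimethylpropanoate), via benzyl disiloxanyl ether 10 (not isolated)
Conditions: LiBr, Me3SiCl, (HMe2Si)2O, MeCN, rt → 50 °C
Reagents that add atoms: lithium bromide, [Li+].[Br-]
Why: One-pot reductive bromination, in which Me3SiBr (from Me3SiCl and LiBr) promotes hydrosilylation of the aldehyde to silyl ether 10 and then exchanges the benzylic silyloxy group for bromide; aryl pivalates are inert and no stereocentre is formed.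

**Step 5**
Reactants: 7 methyl (E)-4-[(4S)-4-benzyl-2-oxo-1,3-oxazolidin-3-yl]-4-oxo-2-(3,4,5-trimethoxybenzylidene)butanoate; 11 5-(bromomethyl)-3-methoxy-1,2-phenylene bis(2,2-dimethylpropanoate)
Product: 13 methyl (2E,3S)-3-{[(4S)-4-benzyl-2-oxo-1,3-oxazolidin-3-yl]carbonyl}-4-[3-methoxy-4,5-bis(pivaloyloxy)phenyl]-2-(3,4,5-trimethoxybenzylidene)butanoate, via sodium Z-enolate 12 (not isolated)
Conditions: NaN(SiMe3)2 (1.0 equiv), THF, −78 °C; then 11 (1.2 equiv), −78 → −40 °C; AcOH quench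
Reagents that add atoms: none
Why: Evans asymmetric alkylation, in which the chelated Z-enolate 12 is benzylated at its α-carbon (C8) on the face opposite the auxiliary benzyl group, which for the (S)-auxiliary gives the 8S centre (later C3 of the tetralin); the cross-conjugated alkene should keep its E geometry at −78 °C and the hindered pivalates should not be attacked.

**Step 6**
Reactants: 13 methyl (2E,3S)-3-{[(4S)-4-benzyl-2-oxo-1,3-oxazolidin-3-yl]carbonyl}-4-[3-methoxy-4,5-bis(pivaloyloxy)phenyl]-2-(3,4,5-trimethoxybenzylidene)butanoate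
Product: 15 methyl (1S,2S,3S)-3-{[(4S)-4-benzyl-2-oxo-1,3-oxazolidin-3-yl]carbonyl}-6-methoxy-7,8-bis(pivaloyloxy)-1-(3,4,5-trimethoxyphenyl)-1,2,3,4-tetrahydronaphthalene-2-carboxylate, via ketene hemiacetal 14 (not isolated)
Conditions: CF3SO3H (2 equiv), CH2Cl2 (0.02 M), −20 → 0 °C; aq. NaHCO3
Reagents that add atoms: none
Why: Proposed new method: O-protonation of the trimethoxycinnamate ester makes C7' a p-methoxybenzylic, quinone-methide-like cation that ring A attacks at C6 (para to OMe, the acyloxy groups being weak donors) in a six-ring Friedel–Crafts conjugate hydroarylation; because the E alkene holds the aryl group syn to C8 and allylic 1,3-strain puts H8 in the alkene plane, the aryl group at the new C1 ends up pseudoaxial and trans to the C3 acyl group (1S), and enol 14 is then C-protonated axially, anti to that aryl group, to give the 2S ester cis to it; the closest known reaction types are the CF3SO3H-mediated cyclisation of dibenzylidenesuccinates to 1-aryl-dihydronaphthalenes and acid-mediated hydroarylation of cinnamates.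

**Step 7**
Reactants: 15 methyl (1S,2S,3S)-3-{[(4S)-4-benzyl-2-oxo-1,3-oxazolidin-3-yl]carbonyl}-6-methoxy-7,8-bis(pivaloyloxy)-1-(3,4,5-trimethoxyphenyl)-1,2,3,4-tetrahydronaphthalene-2-carboxylate
Product: 16 (1S,2S,3S)-2,3-bis(hydroxymethyl)-6-methoxy-1-(3,4,5-trimethoxyphenyl)-1,2,3,4-tetrahydronaphthalene-7,8-diol
Conditions: LiAlH4 (6 equiv), THF, 0 °C → rt; then 1 M HCl under argon
Reagents that add atoms: none
Why: Hydride reduction, in which LiAlH4 turns the methyl ester and the N-acyl oxazolidinone (exocyclic cleavage) into the two CH2OH groups and cleaves both aryl pivalates to the phenols; reduction is faster than enolisation, so C1–C3 are carried through unchanged.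

**Compound list**
1 | 3,4,5-trimethoxybenzaldehyde | COc1cc(C=O)cc(OC)c1OC | starting material
2 | dimethyl succinate | COC(=O)CCC(=O)OC | starting material
3 | methyl 5-oxo-2-(3,4,5-trimethoxyphenyl)oxolane-3-carboxylate (Stobbe lactone, stereoisomer mixture) | COC(=O)C1CC(=O)OC1c1cc(OC)c(OC)c(OC)c1 | intermediate
4 | (E)-3-(methoxycarbonyl)-4-(3,4,5-trimethoxyphenyl)but-3-enoic acid | COC(=O)/C(=C/c1cc(OC)c(OC)c(OC)c1)CC(=O)O | intermediate
5 | (S)-4-benzyl-1,3-oxazolidin-2-one | O=C1N[C@@H](Cc2ccccc2)CO1 | starting material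
6 | (E)-3-(methoxycarbonyl)-4-(3,4,5-trimethoxyphenyl)but-3-enoic 2,2-dimethylpropanoic anhydride | COC(=O)/C(=C/c1cc(OC)c(OC)c(OC)c1)CC(=O)OC(=O)C(C)(C)C | intermediate
7 | methyl (E)-4-[(4S)-4-benzyl-2-oxo-1,3-oxazolidin-3-yl]-4-oxo-2-(3,4,5-trimethoxybenzylidene)butanoate | COC(=O)/C(=C/c1cc(OC)c(OC)c(OC)c1)CC(=O)N1C(=O)OC[C@@H]1Cc1ccccc1 | intermediate
8 | 3,4-dihydroxy-5-methoxybenzaldehyde (5-hydroxyvanillin) | COc1cc(C=O)cc(O)c1O | starting material
9 | 5-formyl-3-methoxy-1,2-phenylene bis(2,2-dimethylpropanoate) | COc1cc(C=O)cc(OC(=O)C(C)(C)C)c1OC(=O)C(C)(C)C | intermediate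
10 | 3-methoxy-5-{[(1,1,3,3-tetramethyldisiloxan-1-yl)oxy]methyl}-1,2-phenylene bis(2,2-dimethylpropanoate) | COc1cc(CO[Si](C)(C)O[SiH](C)C)cc(OC(=O)C(C)(C)C)c1OC(=O)C(C)(C)C | intermediate
11 | 5-(bromomethyl)-3-methoxy-1,2-phenylene bis(2,2-dimethylpropanoate) | COc1cc(CBr)cc(OC(=O)C(C)(C)C)c1OC(=O)C(C)(C)C | intermediate
12 | sodium (1Z,3E)-1-[(4S)-4-benzyl-2-oxo-1,3-oxazolidin-3-yl]-3-(methoxycarbonyl)-4-(3,4,5-trimethoxyphenyl)buta-1,3-dien-1-olate | [Na+].[O-]/C(N1C(=O)OC[C@@H]1Cc1ccccc1)=C\C(C(=O)OC)=C/c1cc(OC)c(OC)c(OC)c1 | intermediate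
13 | methyl (2E,3S)-3-{[(4S)-4-benzyl-2-oxo-1,3-oxazolidin-3-yl]carbonyl}-4-[3-methoxy-4,5-bis(pivaloyloxy)phenyl]-2-(3,4,5-trimethoxybenzylidene)butanoate | COC(=O)/C(=C/c1cc(OC)c(OC)c(OC)c1)[C@@H](C(=O)N1C(=O)OC[C@@H]1Cc1ccccc1)Cc1cc(OC)c(OC(=O)C(C)(C)C)c(OC(=O)C(C)(C)C)c1 | intermediate
14 | (1S,3S) ester enol of 15: C2 carries =C(OH)OMe in place of H and CO2Me | COc1cc2c(c(OC(=O)C(C)(C)C)c1OC(=O)C(C)(C)C)[C@H](c1cc(OC)c(OC)c(OC)c1)C(=C(O)OC)[C@@H](C(=O)N1C(=O)OC[C@@H]1Cc1ccccc1)C2 | intermediate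
15 | methyl (1S,2S,3S)-3-{[(4S)-4-benzyl-2-oxo-1,3-oxazolidin-3-yl]carbonyl}-6-methoxy-7,8-bis(pivaloyloxy)-1-(3,4,5-trimethoxyphenyl)-1,2,3,4-tetrahydronaphthalene-2-carboxylate | COc1cc2c(c(OC(=O)C(C)(C)C)c1OC(=O)C(C)(C)C)[C@H](c1cc(OC)c(OC)c(OC)c1)[C@H](C(=O)OC)[C@@H](C(=O)N1C(=O)OC[C@@H]1Cc1ccccc1)C2 | intermediate
16 | (1S,2S,3S)-2,3-bis(hydroxymethyl)-6-methoxy-1-(3,4,5-trimethoxyphenyl)-1,2,3,4-tetrahydronaphthalene-7,8-diol | COc1cc2c(c(O)c1O)[C@H](c1cc(OC)c(OC)c(OC)c1)[C@H](CO)[C@@H](CO)C2 | target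

**Totals**
Total step count: 7. Longest linear sequence: 5 steps (1 → 4 → 7 → 13 → 15 → 16, and equally 8 → 9 → 11 → 13 → 15 → 16).

**Three steps most likely to fail**

Step 6 is the main risk. The face of C-protonation of enol 14 (C2) is untested, the protonated enoate could lose its E geometry before closure (C1), and some attack at C2 of ring A is possible. The fallback sets out from 13 and comes back at 15, and it sets C2 in a separate base-mediated operation instead of in the acid step. If the closure gives mainly the 1,2-trans ester, methyl (1S,2R,3S)-3-{[(4S)-4-benzyl-2-oxo-1,3-oxazolidin-3-yl]carbonyl}-6-methoxy-7,8-bis(pivaloyloxy)-1-(3,4,5-trimethoxyphenyl)-1,2,3,4-tetrahydronaphthalene-2-carboxylate F6, this is treated with LiN(i-Pr)2 (THF, −78 °C; the imide α-hydrogen at C3 is shielded by allylic strain) and then quenched with 2,6-di-tert-butyl-4-methylphenol. Kinetic protonation on the face anti to the pseudoaxial aryl group gives 15.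

Step 5 is the next risk. The enolate α-carbon carries a bulky alkenyl group, γ-attack or loss of alkene geometry in the dienolate is possible, and the product C8–H is doubly activated. The fallback sets out from 5 and 11 and comes back at 16; it makes the C7–C8 bond first on a plain succinyl imide and installs the benzylidene afterwards.
- 5 is N-acylated (n-BuLi, THF, −78 °C; methyl 4-chloro-4-oxobutanoate) to methyl 4-[(4S)-4-benzyl-2-oxo-1,3-oxazolidin-3-yl]-4-oxobutanoate F1.
- F1 is benzylated with 11 under the conditions of step 5, with the same facial sense, to methyl (3S)-3-{[(4S)-4-benzyl-2-oxo-1,3-oxazolidin-3-yl]carbonyl}-4-[3-methoxy-4,5-bis(pivaloyloxy)phenyl]butanoate F2.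
- A Stobbe-type condensation of F2 with 1 (LiN(SiMe3)2, 2.2 equiv, THF, −78 °C → rt) follows; the ester CH2 is enolised because the branched imide α-C–H is shielded. The aldolate displaces the oxazolidinone to give the lactone methyl (4S)-4-[3-methoxy-4,5-bis(pivaloyloxy)benzyl]-5-oxo-2-(3,4,5-trimethoxyphenyl)oxolane-3-carboxylate F3.
- E1cB opening of F3 gives (2S,3E)-2-[3-methoxy-4,5-bis(pivaloyloxy)benzyl]-3-(methoxycarbonyl)-4-(3,4,5-trimethoxyphenyl)but-3-enoic acid F4.
- F4 is closed with CF3SO3H as in step 6 to (1S,2S,3S)-6-methoxy-2-(methoxycarbonyl)-7,8-bis(pivaloyloxy)-1-(3,4,5-trimethoxyphenyl)-1,2,3,4-tetrahydronaphthalene-3-carboxylic acid F5, and LiAlH4 (THF, 0 °C → rt) converts F5 into 16.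

Step 7 is the third risk. The imide sits on a hindered ring carbon, so hydride may open the oxazolidinone ring instead (giving an amide that LiAlH4 reduces to an amine), and the catechol product is air-sensitive. The fallback sets out from 15 and comes back at 16. The auxiliary is removed first by Yb(OSO2CF3)3-catalysed methanolysis (MeOH, 60 °C; chelation activates only the exocyclic carbonyl) to give dimethyl (1S,2S,3S)-6-methoxy-7,8-bis(pivaloyloxy)-1-(3,4,5-trimethoxyphenyl)-1,2,3,4-tetrahydronaphthalene-2,3-dicarboxylate F7. The simple diester and the pivalates are then reduced with LiAlH4 (THF, 0 °C; acidic work-up under argon) to 16.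

**Further compounds**
F1 | step 5 | methyl 4-[(4S)-4-benzyl-2-oxo-1,3-oxazolidin-3-yl]-4-oxobutanoate | COC(=O)CCC(=O)N1C(=O)OC[C@@H]1Cc1ccccc1
F2 | step 5 | methyl (3S)-3-{[(4S)-4-benzyl-2-oxo-1,3-oxazolidin-3-yl]carbonyl}-4-[3-methoxy-4,5-bis(pivaloyloxy)phenyl]butanoate | COC(=O)C[C@@H](C(=O)N1C(=O)OC[C@@H]1Cc1ccccc1)Cc1cc(OC)c(OC(=O)C(C)(C)C)c(OC(=O)C(C)(C)C)c1
F3 | step 5 | methyl (4S)-4-[3-methoxy-4,5-bis(pivaloyloxy)benzyl]-5-oxo-2-(3,4,5-trimethoxyphenyl)oxolane-3-carboxylate (C2/C3 stereoisomer mixture) | COC(=O)C1C(c2cc(OC)c(OC)c(OC)c2)OC(=O)[C@H]1Cc1cc(OC)c(OC(=O)C(C)(C)C)c(OC(=O)C(C)(C)C)c1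
F4 | step 5 | (2S,3E)-2-[3-methoxy-4,5-bis(pivaloyloxy)benzyl]-3-(methoxycarbonyl)-4-(3,4,5-trimethoxyphenyl)but-3-enoic acid | COC(=O)/C(=C/c1cc(OC)c(OC)c(OC)c1)[C@@H](C(=O)O)Cc1cc(OC)c(OC(=O)C(C)(C)C)c(OC(=O)C(C)(C)C)c1
F5 | step 5 | (1S,2S,3S)-6-methoxy-2-(methoxycarbonyl)-7,8-bis(pivaloyloxy)-1-(3,4,5-trimethoxyphenyl)-1,2,3,4-tetrahydronaphthalene-3-carboxylic acid | COc1cc2c(c(OC(=O)C(C)(C)C)c1OC(=O)C(C)(C)C)[C@H](c1cc(OC)c(OC)c(OC)c1)[C@H](C(=O)OC)[C@@H](C(=O)O)C2
F6 | step 6 | methyl (1S,2R,3S)-3-{[(4S)-4-benzyl-2-oxo-1,3-oxazolidin-3-yl]carbonyl}-6-methoxy-7,8-bis(pivaloyloxy)-1-(3,4,5-trimethoxyphenyl)-1,2,3,4-tetrahydronaphthalene-2-carboxylate (C2 epimer of 15) | COc1cc2c(c(OC(=O)C(C)(C)C)c1OC(=O)C(C)(C)C)[C@H](c1cc(OC)c(OC)c(OC)c1)[C@@H](C(=O)OC)[C@@H](C(=O)N1C(=O)OC[C@@H]1Cc1ccccc1)C2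
F7 | step 7 | dimethyl (1S,2S,3S)-6-methoxy-7,8-bis(pivaloyloxy)-1-(3,4,5-trimethoxyphenyl)-1,2,3,4-tetrahydronaphthalene-2,3-dicarboxylate | COc1cc2c(c(OC(=O)C(C)(C)C)c1OC(=O)C(C)(C)C)[C@H](c1cc(OC)c(OC)c(OC)c1)[C@H](C(=O)OC)[C@@H](C(=O)OC)C2
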